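**Retrosynthetic overview**
1. Target ⇒ (epoxidation of C12=C13, acetylation, α-methylenation of the lactone, hydroxyl-directed hydrogenation of C5=C10) ⇒ a tetracyclic cyclohepta-1,4-diene carrying rings A–D.
2. Ring C (seven-membered) ⇒ one-pot Negishi coupling / divinylcyclopropane–cycloheptadiene [3,3] rearrangement of a ring-B enol triflate (at C5) with an enantiopure cis-2-iodo-1-methyl-1-vinylcyclopropane (C10–C15): C5–C10 first, then C6–C14.
3. Enabling feature: the quaternary carbon C6 (ring B/ring C junction, methyl C16) is bonded to C5 and is separated only by C14 from the C12=C13 unit that becomes the oxirane; the C6–C14 bond flanked by C12=C13 and a temporary C5=C10 bond is the retron of a cis-1,2-dialkenylcyclopropane (C10, C11, C12).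
4. Enol triflate ⇒ enone ⇒ ring D by directed epoxidation and epoxy-acid lactonization ⇒ ring A by ring-closing enyne metathesis ⇒ ring B by an auxiliary-controlled Diels–Alder reaction of isoprene followed by enolate allylation (quaternary C9).
5. Order of ring formation: B, A, D, a temporary cyclopropane, then C; the oxirane is put on last.

Key step: step 19

Numbering and faces used in the names: C1–C4 and C9 form the five-membered carbocycle (ring A), C4–C9 the six-membered ring (ring B), C5, C6 and C10–C14 the seven-membered ring (ring C); C15 is the methyl on C12, C16 the methyl on C6, C17 the CH2O carbon on C9, C18–C20 the lactone carbons on C3 (ring D runs C3–C18–C19–O–C2); β is the face of ring B that carries C17.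
Remark: the oxirane is treated as a functional group and is installed by epoxidation once all carbocycles and the lactone are in place.

**Route**

Step 1
Reactants: 1 (diethoxyphosphoryl)acetic acid; 2 (R)-4-benzyloxazolidin-2-one
Product: 3 (R)-4-benzyl-3-[(diethoxyphosphoryl)acetyl]oxazolidin-2-one
Conditions: N,N'-dicyclohexylcarbodiimide, DMAP (cat.), CH2Cl2, 0 °C → rt
Reagents that add atoms: none
Why: Carbodiimide/DMAP (Steglich-type) N-acylation of the oxazolidinone should give the Horner–Wadsworth–Emmons imide; no stereocenter is formed.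

Step 2
Reactants: 3 phosphonate imide; 4 3-(trimethylsilyl)prop-2-ynal
Product: 5 (R)-4-benzyl-3-[(E)-5-(trimethylsilyl)pent-2-en-4-ynoyl]oxazolidin-2-one
Conditions: LiCl, i-Pr2NEt, MeCN, rt
Reagents that add atoms: none
Why: The Masamune–Roush variant of the Horner–Wadsworth–Emmons olefination is mild enough for the base-sensitive ynal and should give the (E)-enoyl imide.

Step 3
Reactants: 5 enynoyl imide; 6 isoprene
Product: 7 (R)-4-benzyl-3-{[(1R,6R)-4-methyl-6-[(trimethylsilyl)ethynyl]cyclohex-3-en-1-yl]carbonyl}oxazolidin-2-one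
Conditions: Et2AlCl (1.4 equiv), CH2Cl2, −40 → −20 °C
Reagents that add atoms: none
Why: Auxiliary-controlled Lewis acid-promoted Diels–Alder reaction: in the Et2AlCl-chelated s-cis imide the benzyl group of the (R)-auxiliary shields the Cα-Si face, so isoprene should add to the Cα-Re face with its methyl-bearing carbon para to the acyl-bearing carbon, which sets the future C4 (6R in the cyclohexene) and closes ring B.

Step 4
Reactants: 7 Diels–Alder adduct
Product: 8 methyl (1R,6R)-6-ethynyl-4-methylcyclohex-3-ene-1-carboxylate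
Conditions: NaOMe, MeOH, 0 °C → rt
Reagents that add atoms: methanol, SMILES CO
Why: Methoxide transesterification of the imide (auxiliary recovered) should also remove the alkynyl silyl group; any epimerization α to the ester is harmless because that carbon is enolized in step 5.

Step 5
Reactants: 8 ester; 9 allyl bromide
Product: 11 methyl (1S,6S)-6-ethynyl-4-methyl-1-(prop-2-en-1-yl)cyclohex-3-ene-1-carboxylate, via dilithium enolate-acetylide 10 (not isolated)
Conditions: LiN(i-Pr)2 (2.2 equiv), THF, −78 °C; then 9, −78 → −20 °C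
Reagents that add atoms: none
Why: Ester enolate alkylation: allylic 1,3-strain should hold the neighbouring ethynyl group pseudoaxial, so allyl bromide attacks the exocyclic enolate anti to it and the quaternary C9 is formed with allyl trans to ethynyl, the relationship that later becomes the trans A/B ring fusion.

Step 6
Reactants: 11 quaternary ester
Product: 12 [(1S,6S)-6-ethynyl-4-methyl-1-(prop-2-en-1-yl)cyclohex-3-en-1-yl]methanol
Conditions: LiAlH4, Et2O, 0 °C
Reagents that add atoms: none
Why: Hydride reduction of the ester to the primary alcohol (C17) should leave the alkyne and both alkenes untouched.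

Step 7
Reactants: 12 alcohol
Product: 13 tert-butyldimethylsilyl ether of 12
Conditions: TBSCl, imidazole, DMF, rt
Reagents that add atoms: tert-butyldimethylsilyl chloride, SMILES CC(C)(C)[Si](C)(C)Cl
Why: Standard silylation protects the C17 hydroxyl so that it cannot compete in the directed epoxidation and the oxidation of steps 10 and 11.

Step 8
Reactants: 13 1,6-enyne
Product: 14 trans-fused ring A/ring B diene (C2=C3 and C6=C7; ethenyl on C3; 4α-H; 9β-CH2OTBS)
Conditions: second-generation Grubbs catalyst RuCl2(=CHPh)(H2IMes)(PCy3) (5 mol %), ethylene (1 atm), CH2Cl2, 40 °C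
Reagents that add atoms: none
Why: Ring-closing enyne metathesis (exo mode) of the 1,6-enyne should close ring A as a 1-vinylcyclopentene; the trans ring fusion is already fixed by C4 and C9.

Step 9
Reactants: 14 diene
Product: 16 homoallylic alcohol (19-hydroxy; C2=C3 and C6=C7 retained), via B-alkyl-9-borabicyclononane 15 (not isolated)
Conditions: 9-borabicyclo[3.3.1]nonane (9-BBN), THF, 0 °C → rt; then NaOH, H2O2, 0 °C
Reagents that add atoms: hydrogen peroxide, SMILES OO
Why: Hydroboration–oxidation with the bulky borane should select the monosubstituted terminal alkene over both trisubstituted alkenes and place the hydroxyl on the terminal carbon C19.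

Step 10
Reactants: 16 homoallylic alcohol
Product: 17 2α,3α-epoxide of 16
Conditions: VO(acac)2 (5 mol %), t-BuOOH, CH2Cl2, 0 °C → rt
Reagents that add atoms: tert-butyl hydroperoxide, SMILES CC(C)(C)OO
Why: Hydroxyl-directed vanadium-catalysed epoxidation: the homoallylic C19 hydroxyl should select C2=C3 over the remote C6=C7, and the β-axial C17 group on C9 should force attack on the α face.

Step 11
Reactants: 17 epoxy alcohol
Product: 20 hydroxy lactone (3α-hydroxy-19,2β-olide; ring D cis-fused on the β face; C6=C7; 17-OTBS), via 2α,3α-epoxy aldehyde 18 (not isolated), via 2α,3α-epoxy acid 19 (not isolated)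
Conditions: TEMPO (20 mol %), PhI(OAc)2 (2.5 equiv), MeCN/H2O (1:1), rt; then camphorsulfonic acid (cat.), CH2Cl2, rt
Reagents that add atoms: water, SMILES O
Why: Nitroxyl-catalysed oxidation of the primary alcohol to the acid followed by anti opening of the β,γ-epoxy acid at C2 (lactonization) should close ring D; inversion at C2 puts the lactone oxygen β and retention at C3 leaves the hydroxyl α.

Step 12
Reactants: 20 hydroxy lactone
Product: 21 bis-silyl ether (3α-OTBS; 17-OTBS)
Conditions: TBSOTf, 2,6-lutidine, CH2Cl2, 0 °C → rt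
Reagents that add atoms: tert-butyldimethylsilyl trifluoromethanesulfonate, SMILES CC(C)(C)[Si](C)(C)OS(=O)(=O)C(F)(F)F
Why: Silyl triflate silylation of the tertiary alcohol blocks retro-aldol and elimination pathways once C5 becomes a ketone and later prevents this hydroxyl from directing hydrogenation to the wrong face.

Step 13
Reactants: 21 bis-silyl ether
Product: 23 enone (5-oxo; C6=C7), via C5 allylic alcohol 22 (not isolated)
Conditions: SeO2 (0.5 equiv), t-BuOOH, CH2Cl2, rt; then Dess–Martin periodinane, NaHCO3, CH2Cl2, rt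
Reagents that add atoms: selenium dioxide, SMILES O=[Se]=O, reoxidized by tert-butyl hydroperoxide, SMILES CC(C)(C)OO
Why: Selenium dioxide allylic oxidation (ene reaction then [2,3]-shift) should functionalize the ring CH2 attached to the more substituted alkene carbon, that is C5, and Dess–Martin oxidation converges both epimers to the enone.

Step 14
Reactants: 23 enone
Product: 25 enol triflate (5-trifluoromethanesulfonyloxy; C5=C6), via lithium enolate 24 (not isolated)
Conditions: LiBH(s-Bu)3 (1.1 equiv), THF, −78 °C; then Comins' reagent, −78 → 0 °C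
Reagents that add atoms: N-(5-chloropyridin-2-yl)bis(trifluoromethanesulfonyl)imide (Comins' reagent), SMILES O=S(=O)(N(c1ccc(Cl)cn1)S(=O)(=O)C(F)(F)F)C(F)(F)F
Why: Conjugate reduction of the 2-methylcyclohexenone generates the C5–C6 enolate regiospecifically, away from the epimerizable C4, and O-sulfonylation should fix it as the tetrasubstituted enol triflate.

Step 15
Reactants: 26 propargyl alcohol
Product: 28 (Z)-3-iodo-2-methylprop-2-en-1-ol, via cyclic alkenylmagnesium alkoxide 27 (not isolated)
Conditions: MeMgBr (2.5 equiv), CuI (10 mol %), THF, −10 °C → rt; then iodine, −10 °C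
Reagents that add atoms: methylmagnesium bromide, SMILES C[Mg]Br; iodine, SMILES [I][I]
Why: Copper-catalysed, chelation-controlled anti carbomagnesiation of the propargylic alkoxide followed by iodinolysis should give the Z iodide with iodine cis to the hydroxymethyl group.

Step 16
Reactants: 28 (Z)-iodo alcohol
Product: 29 [(1S,2S)-2-iodo-1-methylcyclopropyl]methanol
Conditions: Et2Zn, CH2I2, DME, (4S,5S)-2-butyl-N,N,N',N'-tetramethyl-1,3,2-dioxaborolane-4,5-dicarboxamide, CH2Cl2, −10 °C → rt
Reagents that add atoms: diiodomethane, SMILES C(I)I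
Why: Charette asymmetric Simmons–Smith cyclopropanation is stereospecific (iodine and hydroxymethyl stay cis) and the (4S,5S) dioxaborolane should deliver methylene to the face that gives the (1S,2S) product.

Step 17
Reactants: 29 cyclopropylmethanol
Product: 30 (1S,2S)-2-iodo-1-methylcyclopropane-1-carbaldehyde
Conditions: Dess–Martin periodinane, NaHCO3, CH2Cl2, 0 °C
Reagents that add atoms: none
Why: Buffered Dess–Martin oxidation should give the non-enolizable aldehyde without touching the cyclopropyl iodide.

Step 18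
Reactants: 30 aldehyde
Product: 31 (1S,2S)-1-ethenyl-2-iodo-1-methylcyclopropane
Conditions: Ph3PCH3Br, KOt-Bu, THF, 0 °C
Reagents that add atoms: methyltriphenylphosphonium bromide, SMILES C[P+](c1ccccc1)(c1ccccc1)c1ccccc1.[Br-]
Why: Wittig methylenation installs the vinyl group (C13=C14) cis to iodine; the volatile product is carried on as a solution.

Step 19
Reactants: 25 enol triflate; 31 (1S,2S)-1-ethenyl-2-iodo-1-methylcyclopropane
Product: 35 tetracyclic diene (rings A–D; C5=C10 and C12=C13; 6α-methyl; 3α-OTBS; 17-OTBS), via cyclopropyllithium 32 (not isolated), via cyclopropylzinc chloride 33 (not isolated), via cis-divinylcyclopropane 34 (not isolated)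
Conditions: 31, t-BuLi (2 equiv), Et2O, −78 °C; ZnCl2, THF, −78 °C → rt; then 25, Pd2(dba)3 (5 mol %), SPhos (12 mol %), THF, 50 °C; then toluene, 100 °C
Reagents that add atoms: none
Why: Iodine–lithium exchange on 31 and transmetalation give a configurationally stable cyclopropylzinc that should undergo Negishi coupling with 25 with retention, forming C5–C10 and the cis-1,2-dialkenylcyclopropane 34, which on heating undergoes the divinylcyclopropane–cycloheptadiene rearrangement (a strain-driven [3,3]-sigmatropic shift through the only accessible boat transition state) that breaks C10–C12 and forms C6–C14. The closest known reaction types are the Negishi coupling of cyclopropylzinc halides with alkenyl triflates and the Cope rearrangement of 1-(2-vinylcyclopropyl)cycloalkenes, including cases that create quaternary carbons. Ring C is closed by this pericyclic ring expansion of the cyclopropane (three-membered to seven-membered), not by a polar or radical cyclization. The only new stereocenter, quaternary C6, is controlled by the cyclopropane stereocenters C10 and C12: bond breaking and bond making are suprafacial on the C6=C5–C10 unit, so the (1S,2S) fragment delivers C14 to the β face of C6 and leaves the C16 methyl α. The step needs retention of the cis geometry in the coupling and full stereospecificity in the rearrangement; the first is secured by the configurational stability of cyclopropyl metals, the second by the fact that only the endo,endo boat can give a cis,cis-cycloheptadiene, while the methyl group on C6 only raises the temperature required. Both new double bonds fall where they are needed: C12=C13 for the oxirane and C5=C10 for the hydrogenation that sets C5.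

Step 20
Reactants: 35 tetracyclic diene
Product: 36 17-alcohol (3α-OTBS retained)
Conditions: HF·pyridine, pyridine, THF, 0 °C
Reagents that add atoms: none
Why: Buffered fluoride desilylation should cleave the primary silyl ether much faster than the hindered tertiary one.

Step 21
Reactants: 36 17-alcohol
Product: 37 5β-H compound (C5=C10 reduced; trans B/C fusion; C12=C13 retained)
Conditions: [Rh(nbd)(dppb)]BF4 (10 mol %), H2 (50 bar), CH2Cl2, rt
Reagents that add atoms: none
Why: Hydroxyl-directed homogeneous hydrogenation: the C17 hydroxyl, 1,3-diaxial to C5, should bind the cationic rhodium catalyst and deliver hydrogen to the β face of C5=C10, while the undirected trisubstituted C12=C13 alkene is not reduced by this catalyst.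

Step 22
Reactants: 37 5β-H compound
Product: 38 diol (3α,17-dihydroxy)
Conditions: aq. HF, MeCN, rt → 40 °C
Reagents that add atoms: none
Why: Acidic fluoride desilylation of the tertiary silyl ether frees the C3 hydroxyl, which is needed as an alkoxide in step 23 so that the lactone enolate cannot eliminate it.

Step 23
Reactants: 38 diol
Product: 42 α-methylene lactone (18(20)-ene; 3α,17-diol), via trilithium salt 39 (not isolated), via Mannich base 40 (not isolated), via methiodide 41 (not isolated)
Conditions: LiN(i-Pr)2 (3.5 equiv), THF, −78 → −40 °C; CH2=NMe2+ I−, −78 °C → rt; then MeI, MeOH, rt; then aq. NaHCO3, CH2Cl2, rt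
Reagents that add atoms: N,N-dimethylmethyleneiminium iodide (Eschenmoser's salt), SMILES C=[N+](C)C.[I-]
Why: α-Methylenation of the lactone by Mannich reaction of its enolate (the β-alkoxide is not a leaving group), quaternization and Hofmann-type elimination; the new double bond can only be exocyclic because C3 bears no hydrogen.

Step 24
Reactants: 42 α-methylene lactone diol
Product: 43 17-acetate
Conditions: Ac2O, pyridine, CH2Cl2, 0 °C
Reagents that add atoms: acetic anhydride, SMILES CC(=O)OC(C)=O
Why: Acylation should be selective for the primary C17 hydroxyl; the tertiary C3 hydroxyl does not react without a nucleophilic catalyst.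

Step 25
Reactants: 43 17-acetate
Product: 44 target CNP0404717.1 (17-acetoxy-12β,13β-epoxy-3α-hydroxy-18(20)-en-19,2β-olide; 4α-H; 5β-H; 6α-CH3)
Conditions: m-CPBA, NaHCO3, CH2Cl2, 0 °C
Reagents that add atoms: 3-chloroperoxybenzoic acid, SMILES O=C(OO)c1cccc(Cl)c1
Why: Prilezhaev epoxidation should take the electron-rich trisubstituted C12=C13 alkene and leave the electron-poor α-methylene lactone, with the peracid approaching anti to the axial α-methyl C16 on the neighbouring C6 to give the 12β,13β-oxirane.

**Compound list**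
1 | (diethoxyphosphoryl)acetic acid | CCOP(=O)(OCC)CC(=O)O | starting material
2 | (R)-4-benzyloxazolidin-2-one | O=C1N[C@H](Cc2ccccc2)CO1 | starting material
3 | (R)-4-benzyl-3-[(diethoxyphosphoryl)acetyl]oxazolidin-2-one | CCOP(=O)(OCC)CC(=O)N1[C@H](Cc2ccccc2)COC1=O | intermediate
4 | 3-(trimethylsilyl)prop-2-ynal | C[Si](C)(C)C#CC=O | starting material
5 | (R)-4-benzyl-3-[(E)-5-(trimethylsilyl)pent-2-en-4-ynoyl]oxazolidin-2-one | C[Si](C)(C)C#C/C=C/C(=O)N1[C@H](Cc2ccccc2)COC1=O | intermediate
6 | isoprene (2-methylbuta-1,3-diene) | C=CC(C)=C | starting material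
7 | (R)-4-benzyl-3-{[(1R,6R)-4-methyl-6-[(trimethylsilyl)ethynyl]cyclohex-3-en-1-yl]carbonyl}oxazolidin-2-one | C[Si](C)(C)C#C[C@@H]1CC(C)=CC[C@H]1C(=O)N2[C@H](Cc3ccccc3)COC2=O | intermediate
8 | methyl (1R,6R)-6-ethynyl-4-methylcyclohex-3-ene-1-carboxylate | C#C[C@@H]1CC(C)=CC[C@H]1C(=O)OC | intermediate
9 | allyl bromide (3-bromoprop-1-ene) | C=CCBr | starting material
10 | dilithium salt of 8 (ester enolate and acetylide) | [Li+].[Li+].[C-]#C[C@@H]1CC(C)=CCC1=C([O-])OC | intermediate
11 | methyl (1S,6S)-6-ethynyl-4-methyl-1-(prop-2-en-1-yl)cyclohex-3-ene-1-carboxylate | C#C[C@@H]1CC(C)=CC[C@]1(CC=C)C(=O)OC | intermediate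
12 | [(1S,6S)-6-ethynyl-4-methyl-1-(prop-2-en-1-yl)cyclohex-3-en-1-yl]methanol | C#C[C@@H]1CC(C)=CC[C@]1(CC=C)CO | intermediate
13 | tert-butyldimethylsilyl ether of 12 | C#C[C@@H]1CC(C)=CC[C@]1(CC=C)CO[Si](C)(C)C(C)(C)C | intermediate
14 | trans-fused ring A/ring B diene: C2=C3 and C6=C7, ethenyl (C18=C19) on C3, methyl C16 on C6, 4α-H, 9β-CH2OTBS | C=CC1=CC[C@]2(CO[Si](C)(C)C(C)(C)C)CC=C(C)C[C@@H]12 | intermediate
15 | B-alkyl-9-borabicyclo[3.3.1]nonane from 14 (boron on C19) | C(CB1C2CCCC1CCC2)C1=CC[C@]2(CO[Si](C)(C)C(C)(C)C)CC=C(C)C[C@@H]12 | intermediate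
16 | homoallylic alcohol: C3 carries CH2CH2OH (C18, C19); C2=C3 and C6=C7 | OCCC1=CC[C@]2(CO[Si](C)(C)C(C)(C)C)CC=C(C)C[C@@H]12 | intermediate
17 | 2α,3α-epoxide of 16 | OCC[C@@]12O[C@@H]1C[C@]3(CO[Si](C)(C)C(C)(C)C)CC=C(C)C[C@@H]23 | intermediate
18 | 2α,3α-epoxy aldehyde (C19 aldehyde) | O=CC[C@@]12O[C@@H]1C[C@]3(CO[Si](C)(C)C(C)(C)C)CC=C(C)C[C@@H]23 | intermediate
19 | 2α,3α-epoxy acid (C19 acid) | OC(=O)C[C@@]12O[C@@H]1C[C@]3(CO[Si](C)(C)C(C)(C)C)CC=C(C)C[C@@H]23 | intermediate
20 | hydroxy lactone: 3α-hydroxy-19,2β-olide, C6=C7, 17-OTBS | C1C(=O)O[C@H]2C[C@]3(CO[Si](C)(C)C(C)(C)C)CC=C(C)C[C@H]3[C@@]12O | intermediate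
21 | bis-silyl ether: 3α-OTBS, 17-OTBS | C1C(=O)O[C@H]2C[C@]3(CO[Si](C)(C)C(C)(C)C)CC=C(C)C[C@H]3[C@@]12O[Si](C)(C)C(C)(C)C | intermediate
22 | C5 allylic alcohol (both C5 epimers), C6=C7 | C1C(=O)O[C@H]2C[C@]3(CO[Si](C)(C)C(C)(C)C)CC=C(C)C(O)[C@H]3[C@@]12O[Si](C)(C)C(C)(C)C | intermediate
23 | enone: 5-oxo, C6=C7 | C1C(=O)O[C@H]2C[C@]3(CO[Si](C)(C)C(C)(C)C)CC=C(C)C(=O)[C@H]3[C@@]12O[Si](C)(C)C(C)(C)C | intermediate
24 | lithium enolate: C5–OLi, C5=C6 | [Li+].C1C(=O)O[C@H]2C[C@]3(CO[Si](C)(C)C(C)(C)C)CCC(C)=C([O-])[C@H]3[C@@]12O[Si](C)(C)C(C)(C)C | intermediate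
25 | enol triflate: 5-trifluoromethanesulfonyloxy, C5=C6 | C1C(=O)O[C@H]2C[C@]3(CO[Si](C)(C)C(C)(C)C)CCC(C)=C(OS(=O)(=O)C(F)(F)F)[C@H]3[C@@]12O[Si](C)(C)C(C)(C)C | intermediate
26 | propargyl alcohol (prop-2-yn-1-ol) | C#CCO | starting material
27 | cyclic (Z)-alkenylmagnesium alkoxide (4-methyl-2,5-dihydro-1,2-oxamagnesole) | CC1=C[Mg]OC1 | intermediate
28 | (Z)-3-iodo-2-methylprop-2-en-1-ol | OC/C(C)=C\I | intermediate
29 | [(1S,2S)-2-iodo-1-methylcyclopropyl]methanol | I[C@H]1C[C@@]1(C)CO | intermediate
30 | (1S,2S)-2-iodo-1-methylcyclopropane-1-carbaldehyde | I[C@H]1C[C@@]1(C)C=O | intermediate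
31 | (1S,2S)-1-ethenyl-2-iodo-1-methylcyclopropane | I[C@H]1C[C@@]1(C)C=C | intermediate
32 | cyclopropyllithium from 31 (configuration retained) | [Li][C@H]1C[C@@]1(C)C=C | intermediate
33 | cyclopropylzinc chloride from 32 (configuration retained) | Cl[Zn][C@H]1C[C@@]1(C)C=C | intermediate
34 | cis-divinylcyclopropane: 25 with the triflate replaced by the cis-2-ethenyl-2-methylcyclopropyl group (C10 on C5; C11; C12 with methyl C15 and ethenyl C13=C14) | C1C(=O)O[C@H]2C[C@]3(CO[Si](C)(C)C(C)(C)C)CCC(C)=C([C@H]4C[C@@]4(C)C=C)[C@H]3[C@@]12O[Si](C)(C)C(C)(C)C | intermediate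
35 | tetracyclic diene: rings A–D, C5=C10 and C12=C13, 6α-methyl, 3α-OTBS, 17-OTBS | C1C(=O)O[C@H]2C[C@]3(CO[Si](C)(C)C(C)(C)C)CC[C@@]4(C)CC=C(C)CC=C4[C@H]3[C@@]12O[Si](C)(C)C(C)(C)C | intermediate
36 | 17-alcohol of 35 (3α-OTBS) | C1C(=O)O[C@H]2C[C@]3(CO)CC[C@@]4(C)CC=C(C)CC=C4[C@H]3[C@@]12O[Si](C)(C)C(C)(C)C | intermediate
37 | 5β-H compound: trans B/C fusion, C12=C13, 17-OH, 3α-OTBS | C1C(=O)O[C@H]2C[C@]3(CO)CC[C@@]4(C)CC=C(C)CC[C@@H]4[C@H]3[C@@]12O[Si](C)(C)C(C)(C)C | intermediate
38 | diol: 3α,17-dihydroxy, C12=C13, saturated lactone | C1C(=O)O[C@H]2C[C@]3(CO)CC[C@@]4(C)CC=C(C)CC[C@@H]4[C@H]3[C@@]12O | intermediate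
39 | trilithium salt of 38 (lactone enolate and two alkoxides) | [Li+].[Li+].[Li+].C1=C([O-])O[C@H]2C[C@]3(C[O-])CC[C@@]4(C)CC=C(C)CC[C@@H]4[C@H]3[C@@]12[O-] | intermediate
40 | Mannich base: 18-(dimethylaminomethyl) lactone (C18 epimers) | CN(C)CC1C(=O)O[C@H]2C[C@]3(CO)CC[C@@]4(C)CC=C(C)CC[C@@H]4[C@H]3[C@@]12O | intermediate
41 | methiodide of 40 | [I-].C[N+](C)(C)CC1C(=O)O[C@H]2C[C@]3(CO)CC[C@@]4(C)CC=C(C)CC[C@@H]4[C@H]3[C@@]12O | intermediate
42 | α-methylene lactone: 18(20)-ene, 3α,17-diol, C12=C13 | C=C1C(=O)O[C@H]2C[C@]3(CO)CC[C@@]4(C)CC=C(C)CC[C@@H]4[C@H]3[C@@]12O | intermediate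
43 | 17-acetate of 42 | C=C1C(=O)O[C@H]2C[C@]3(COC(C)=O)CC[C@@]4(C)CC=C(C)CC[C@@H]4[C@H]3[C@@]12O | intermediate
44 | CNP0404717.1: 17-acetoxy-12β,13β-epoxy-3α-hydroxy-18(20)-en-19,2β-olide (4α-H, 5β-H, 6α-CH3) | C=C1C(=O)O[C@H]2C[C@]3(COC(C)=O)CC[C@@]4(C)C[C@H]5O[C@@]5(C)CC[C@@H]4[C@H]3[C@@]12O | target

**Step count**
Total: 25 steps. Longest linear sequence: 21 steps (steps 1–14 and 19–25, from 1 and 2 to 44); the cyclopropane branch is 4 steps (15–18).

**Steps most likely to fail, with fallbacks**

Step 19. The cross-coupling may stall at oxidative addition or transmetalation, because the tetrasubstituted triflate sits between C4 and the C6 methyl group and the cyclopropyl partner is secondary and neopentyl-like; the cyclopropylzinc may also be protonated before it couples. Fallback, from 25 back to 35: the cyclopropane is built on the core instead of being coupled. Carbomagnesiation of 26 as in step 15, quenched with Bu3SnCl instead of iodine, should give (Z)-2-methyl-3-(tributylstannyl)prop-2-en-1-ol F1. Stille coupling of 25 with F1 (Pd(PPh3)4, CuCl, LiCl, DMSO, 60 °C), a much less demanding sp2–sp2 coupling, should give the (Z)-dienol F2. Charette cyclopropanation of F2 with the same (4S,5S) ligand, directed by the allylic hydroxyl, should give the cyclopropylmethanol F3. Dess–Martin oxidation then gives the cyclopropanecarbaldehyde F4, and Wittig methylenation (Ph3P=CH2, THF, 0 °C) gives 34, which rearranges to 35 on warming in toluene.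

Step 21. Discrimination between the two trisubstituted alkenes may be incomplete, or hydrogen may be delivered from the α face if the hydroxyl does not bind. Fallback, from 35 back to 44: the competing alkene is removed before the hydrogenation. m-CPBA on 35 should epoxidize the more accessible C12=C13 bond to give the 12β,13β-epoxide F5, and HF·pyridine then gives the 17-alcohol F6. Hydrogenation, now with one alkene left and therefore also possible with the more active [Ir(cod)(PCy3)(py)]PF6, should give the 5β-H epoxide F7, and aqueous HF gives the epoxy diol F8. The methylenation of step 23 (trilithium salt F9, Mannich base F10, methiodide F11) gives the α-methylene epoxy diol F12, and acetylation as in step 24 gives 44.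

Step 25. Facial selectivity of peracid attack on the flexible cycloheptene may be poor or reversed. Fallback, from 43 back to 44: the same steric bias is used in the opposite sense through a halohydrin. NBS in aqueous THF should form the bromonium ion on the α face, and water opens it at the tertiary C12 from the β face to give the 13α-bromo-12β-hydroxy compound F13. K2CO3 in acetone then closes the 12β,13β-oxirane of 44 with inversion at C13.

**Further compounds**
F1 | step 19 | (Z)-2-methyl-3-(tributylstannyl)prop-2-en-1-ol | CCCC[Sn](CCCC)(CCCC)/C=C(C)\CO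
F2 | step 19 | (Z)-dienol: 25 with the triflate replaced by (Z)-CH=C(CH3)CH2OH | C1C(=O)O[C@H]2C[C@]3(CO[Si](C)(C)C(C)(C)C)CCC(C)=C(/C=C(C)\CO)[C@H]3[C@@]12O[Si](C)(C)C(C)(C)C
F3 | step 19 | cyclopropylmethanol from F2 (C10–C11–C12 cyclopropane, hydroxymethyl cis to C5) | C1C(=O)O[C@H]2C[C@]3(CO[Si](C)(C)C(C)(C)C)CCC(C)=C([C@H]4C[C@@]4(C)CO)[C@H]3[C@@]12O[Si](C)(C)C(C)(C)C
F4 | step 19 | cyclopropanecarbaldehyde from F3 | C1C(=O)O[C@H]2C[C@]3(CO[Si](C)(C)C(C)(C)C)CCC(C)=C([C@H]4C[C@@]4(C)C=O)[C@H]3[C@@]12O[Si](C)(C)C(C)(C)C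
F5 | step 21 | 12β,13β-epoxide of 35 (C5=C10 retained) | C1C(=O)O[C@H]2C[C@]3(CO[Si](C)(C)C(C)(C)C)CC[C@@]4(C)C[C@H]5O[C@@]5(C)CC=C4[C@H]3[C@@]12O[Si](C)(C)C(C)(C)C
F6 | step 21 | 17-alcohol of F5 | C1C(=O)O[C@H]2C[C@]3(CO)CC[C@@]4(C)C[C@H]5O[C@@]5(C)CC=C4[C@H]3[C@@]12O[Si](C)(C)C(C)(C)C
F7 | step 21 | 5β-H epoxide (3α-OTBS, 17-OH) | C1C(=O)O[C@H]2C[C@]3(CO)CC[C@@]4(C)C[C@H]5O[C@@]5(C)CC[C@@H]4[C@H]3[C@@]12O[Si](C)(C)C(C)(C)C
F8 | step 21 | epoxy diol (3α,17-dihydroxy, saturated lactone) | C1C(=O)O[C@H]2C[C@]3(CO)CC[C@@]4(C)C[C@H]5O[C@@]5(C)CC[C@@H]4[C@H]3[C@@]12O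
F9 | step 21 | trilithium salt of F8 | [Li+].[Li+].[Li+].C1=C([O-])O[C@H]2C[C@]3(C[O-])CC[C@@]4(C)C[C@H]5O[C@@]5(C)CC[C@@H]4[C@H]3[C@@]12[O-]
F10 | step 21 | Mannich base of F8 | CN(C)CC1C(=O)O[C@H]2C[C@]3(CO)CC[C@@]4(C)C[C@H]5O[C@@]5(C)CC[C@@H]4[C@H]3[C@@]12O
F11 | step 21 | methiodide of F10 | [I-].C[N+](C)(C)CC1C(=O)O[C@H]2C[C@]3(CO)CC[C@@]4(C)C[C@H]5O[C@@]5(C)CC[C@@H]4[C@H]3[C@@]12O
F12 | step 21 | α-methylene epoxy diol (17-deacetyl target) | C=C1C(=O)O[C@H]2C[C@]3(CO)CC[C@@]4(C)C[C@H]5O[C@@]5(C)CC[C@@H]4[C@H]3[C@@]12O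
F13 | step 25 | 13α-bromo-12β-hydroxy compound from 43 | C=C1C(=O)O[C@H]2C[C@]3(COC(C)=O)CC[C@@]4(C)C[C@H](Br)[C@@](C)(O)CC[C@@H]4[C@H]3[C@@]12O
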